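The numbers in the tables were generated by integration on assumed constants; noise was put on by code.

Counted in millimoles per litre of starting volume, Friday's and Monday's flasks each received 14.0 mM of coupling partner, less than their 20 mM of substrate, so I kept the books on the coupling partner as the limiting reagent.

| flask | substrate | coupling partner | free catalyst | temperature | remark | time |
|---|---|---|---|---|---|---|
| dusk | 20 mM | 14 mM (fed, over 20 s) | 1.8 mM | −25 °C | run made earlier; the fed solution adds 0.10 times the starting volume |  |
| noon | 20 mM | 14 mM (fed, over 20 s) | 4.2 mM | 0 °C | run made earlier; the fed solution adds 0.10 times the starting volume |  |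
| Friday's | 20 mM | 14.0 mM (fed, over 20 s) | 2.0 mM |  | at −20 °C until 20 s, from then on at 20 °C; the fed solution adds 0.10 times the starting volume | 6.0 min |
| Monday's | 20 mM | 14.0 mM (fed, over 20 s) | 6.0 mM |  | at 20 °C throughout; the fed solution adds 0.10 times the starting volume | 6.0 min |

1. the winner by amount of product, in percent of the substrate charged; "neither" if no more than 2 percentage points parts them (Friday's / Monday's / neither)
2. how much product is there at the end, in percent of the substrate charged: Friday's
3. how much product is there at the end, in percent of the substrate charged: Monday's

dusk run (percent of the substrate charged)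

| time / min | product / % | substrate / % |
|---|---|---|
| 1.00 | 50.2 | 48.8 |
| 2.00 | 68.5 | 31.4 |
| 3.00 | 68.6 | 30.4 |
| 4.00 | 69.5 | 30.4 |
| 5.00 | 69.6 | 30.3 |
| 6.00 | 70.4 | 30.6 |

noon run (percent of the substrate charged)

| time / s | product / % | substrate / % |
|---|---|---|
| 12.0 | 21.9 | 77.6 |
| 20.0 | 41.1 | 57.1 |
| 30.0 | 58.2 | 41.0 |
| 40.0 | 65.9 | 33.8 |
| 80.0 | 69.5 | 31.4 |
| 120 | 69.9 | 29.9 |

(scatter of a reading: 0.5 percentage points)

- amounts are per litre of the starting volume; all of the dose is in the solution fed

I worked with the fraction left, supposing that one mole of coupling partner removes one mole of substrate: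

floor = 1 − c(coupling partner)/c(substrate) = 30.0%

This substrate floor is the part of the charged substrate that stays unreacted when each mole of coupling partner has taken one mole of substrate into product. I tested the supposition on the earlier runs, which had the same charges of substrate and coupling partner:

Charged coupling partner, each run: 14 mM
Entered as product, dusk run, 6.00 min: 14.1 mM
Entered as product, noon run, 120 s: 14.0 mM

Substrate read less floor: 0.6 percentage points (dusk), −0.1 points (noon), beside a scatter of 0.5 points

The books closed to about one scatter of a reading. The dusk run had flattened by about 2.00 min. Friday's flask was warmer and richer in catalyst than the dusk run, and its 6.0 min was longer than that. Monday's flask was warmer and richer in catalyst than the noon run. But 20 °C was warmer than either earlier run, so those runs left open whether anything is lost there. My ledger gave 70.0% of product for each flask.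

The forecast said neither, with 67.5% for Friday's and 69% for Monday's, lower than my figure: “I expect both near 70, Friday's slightly lower”.

Friday's flask ended with 70.0% of product and Monday's with 70.0%, so the winner was neither.

    coupling partner + free catalyst → catalyst intermediate A (k = 66.0 L mol⁻¹ s⁻¹, Ea = 43.0 kJ mol⁻¹)
    substrate + catalyst intermediate A ⇌ catalyst intermediate B (K = 27.0 L mol⁻¹, k = 180 L mol⁻¹ s⁻¹, Ea = 41.0 kJ mol⁻¹, ΔH = −72.0 kJ mol⁻¹)
    catalyst intermediate B → free catalyst + product (k = 0.830 s⁻¹, Ea = 58.0 kJ mol⁻¹)
    (constants at −20 °C)

At 0.333 min Friday's flask still held 61.5% of its coupling partner and Monday's 4.71%, yet by 3.00 min each stood at 0%. The floor of 30.0% met the substrate left in Friday's flask, 30.0%, and in Monday's, 30.0%. For a further flask like Monday's but charged with 5.6 mM of coupling partner, the floor came to 72.0%, and that flask ended at 6.00 min with 72.0% of its substrate.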